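## Structural features

The target is pentacyclic. An α,β-unsaturated δ-lactone (ring A: C2, O4, C5, C7, C8, C9) is spiro-joined at C9 to a cyclohexane (ring B: C9, C10, C11, C12, C21, C22). Ring B is cis-fused along C12–C21 to a cyclopentane (ring C: C12, C21, C20, C18, C25), which spans two bridges of a bicyclo[2.2.2]octane (bridgeheads C14 and C25; bridges C12–C13, C18–C16, C30–C31), and a γ-lactone (C25, C26, O27, C28, C30) sits on the C25–C30 bond. There are nine stereocentres, six of them fully substituted (C9, C12, C14, C18, C22, C25), in two contiguous runs: C9–C22–C21–C12–C25–C18 and C25–C30–C31–C14. Seen from C25 the bridges run counter-clockwise C12, C18, C30; the C19 methyl and the C30 hydrogen point into the sector between the C18 and C30 bridges, the C31 hydroxyl points toward the C16 bridge, and the C22 hydroxyl is axial on ring B on the C25/C26 face. Fragile groups are the tertiary C22 alcohol (vinylogous aldol partner of the ring A carbonyl, so retro-aldol under base), the enoate, and the β-hydroxy γ-lactone with its epimerizable C30. The real difficulty is the array of three mutually bonded quaternary carbons C12–C25–C18 inside a cage, the lone C20 methylene that must join C21 to quaternary C18, and the near mirror symmetry of the C18 and C30 bridges. The key step exploits that, in a bicyclo[2.2.2]octane carrying an acetyl group (C21, C22) on C12, the tertiary C18–H bond lies 1,5 to a carbene carbon generated on C21, so inserting that carbon (C20) closes ring C and makes C18 quaternary at once.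

## Logic of the disconnections

43 is cut at C9–C22 and C2–O4 together, giving 42. These two bonds create ring B, the spiro centre and ring A; without them the cage carries only an open chain. The forward step must bring nucleophilic C9 onto the hindered C22 carbonyl, place O24 on the C26 face, and catch the C2 cation with a carboxyl that is cis on C7=C8.

42 is cut at C7=C8 (to 40 and 41), then at C8–C9 (40 via 38 to 36 and 37), then at C9=C2 (36 to 34 and 35). This reduces the chain to a C9 aldehyde using three mild C–C bond formations. The demands are Z geometry at C7=C8 and reaction at the aldehyde or alkene only, in the presence of two ketones and the γ-lactone.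

34 is traced through 33, 32, 31, 30 and 29 to 28 by functional-group changes and one cut, C22–C23. The acetyl group becomes the allylic methyl of a cyclopentene. The forward steps need oxidation at C22 only and the C21 epimer with the acetyl on the C26 face.

28 is cut at C28–C30 and taken back through 26, 24 and 23 to 22. The lactone carbonyl comes from a one-carbon reagent and C26 from an ester. The forward steps need enolization at C30 only, hydride delivery to C31 from the C13 side, and a trans C30/C31 relation.

22 is cut at C18–C20 and C20=C21, giving 20 and 21. This removes ring C and returns C18 to a tertiary C–H centre. The demand is insertion into that one C–H bond with retention.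

20 is traced through 19 to 18 (acetyl to vinyl, ketals to ketones) and 18 is cut at C18–C19, giving 17 and 11. The result is a diketone whose two enolizable bridges are mirror-like. The forward methylation therefore needs reagent control to choose C18, and must place the methyl away from C12.

17 is cut at C13–C14 and taken back through 15 and 14 to 13. The cage opens to a cyclohexane-1,3-dione precursor with a C13 electrophile. The forward step is a C-alkylation at a neopentyl carbon.

13 is cut at C12–C25 by a [3,3] shift (to 10, with 11 for the methyl ester), and 10 at the ester C–O, giving 9 and 7. This joins two quaternary carbons and sets C12, the only stereocentre at that stage, by chirality transfer from C10.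

9 comes from 8 by dearomatization; 7 comes from 5 and 6, 5 from 4, 4 from 3, and 3 from 1 and 2.

## Other disconnections considered

Alternative 1: the cut is C18–C20 with C25–C30 and C14–C31. In the forward step an aromatic ether rearranges at an ortho carbon and the resulting cyclohexadienone is trapped by a tethered β-boryl acrylate, giving the lactone-fused bicyclooctenone boronate A1. In its favour, one thermal operation builds the cage, the γ-lactone and quaternary C18. The E-acrylate fixes the trans C30/C31 relation and the C–B bond gives the C31 hydroxyl with retention; on this point it is better than the chosen plan, which needs a reduction and an epimerization. It is also shorter to the cage. Against it, both ortho carbons carry methyl groups, so C18 and C14 compete in the rearrangement. The face of the cycloaddition depends on telling a methyl from a crotyl group at C18. C12 is left as an alkene carbon, so its quaternary centre and the C12–C21 bond must be made later on a crowded bridge alkene. The chosen plan sets C12 first by chirality transfer and closes ring C by a stereospecific insertion.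

Alternative 2: the cut is C12–C13 and C16–C18. A cyclic β-keto ester adds through C12 to methacrolein A3 and the ketone enolate then closes on the aldehyde, giving the bicyclo[3.2.1]octanone ketol A2. In its favour, two bonds, both bridgehead quaternary centres (C12, C18) and the C14 and C16 centres come from one amine-catalysed annulation of simple parts. In step count to rings C and D it is better than the chosen plan, and its mechanism is equally well understood. Against it, C25 remains a ketone that must become an all-carbon quaternary centre bearing C26 and C30. C14 is only tertiary and must be quaternized when the C30–C31 bridge is built, and C11 arrives as an ester carbon. The hardest cage bonds are thus postponed, whereas the chosen plan takes C14 and C25 from an aromatic ring at the start.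

Alternative 3: the cut is C25–C30 and C26–C28. Dichloroketene A5 adds across an exocyclic C25=C26 methylene to give the spiro dichlorocyclobutanone A4. In its favour, quaternary C25 and all four lactone carbons arrive in one reliable cycloaddition. The chlorines direct the later oxygen insertion to the C26 side and give a handle for the C30–C31 bond. For the lactone this is equal to or better than the carbonate acylation of the chosen plan. Against it, the face of addition on the one-carbon bridge decides C25 with no obvious bias. The methylene must first be made from a very hindered ketone, and ring expansion, dechlorination and cage closure add steps that also set C30 and C31. The chosen plan has C25 in place before any cage bond is made.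

Key step: step 14

## Remarks on the design (before the steps)

- Atom labels C1–O32 follow the target SMILES order and are used in all names.
- Checked and corrected: the stereodescriptors of the insertion substrate and product agree with the target at C12, C14, C18 and C25. One point is corrected: C30–H2 is also 1,5 to the carbene carbon (through C25). It is excluded only because the acetyl occupies the C12 position that faces the C18 bridge.
- Improved substrate: the side chain is carried through the insertion as its (E)-C10=C11 alkene with a benzyl ether on O9, so that C10–H is vinylic and cannot compete. The carbon skeleton, the two bonds formed and the ring closed are unchanged.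
- Assumption: the antipode written for the ruthenium catalyst (step 2) is that expected by analogy; if a small-scale test shows the opposite sense, the mirror-image reagent is used. For the lithium amide (step 11), the enantiomer that delivers 18 is fixed in a small-scale test.

## Steps

Step 1
Reactants: 1 2-(benzyloxy)acetyl chloride; 2 tert-butyldimethyl(prop-2-yn-1-yloxy)silane
Product: 3 1-(benzyloxy)-5-[(tert-butyldimethylsilyl)oxy]pent-3-yn-2-one
Conditions: PdCl2(PPh3)2 (2 mol%), CuI (4 mol%), Et3N, THF, 23 °C
Reagents that add atoms: none
Why: Acyl Sonogashira coupling of an acid chloride with a terminal alkyne gives the ynone directly; no stereocentre is formed.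

Step 2
Reactants: 3 1-(benzyloxy)-5-[(tert-butyldimethylsilyl)oxy]pent-3-yn-2-one
Product: 4 (2R)-1-(benzyloxy)-5-[(tert-butyldimethylsilyl)oxy]pent-3-yn-2-ol
Conditions: RuCl[(S,S)-TsDPEN](p-cymene) (1 mol%), HCO2H/Et3N (5:2), CH2Cl2, 23 °C
Reagents that add atoms: none
Why: Noyori–Ikariya asymmetric transfer hydrogenation of an alkynyl ketone; the alkyne is the π group recognized by the catalyst, which is chosen to give the R carbinol (C10).

Step 3
Reactants: 4 (2R)-1-(benzyloxy)-5-[(tert-butyldimethylsilyl)oxy]pent-3-yn-2-ol
Product: 5 (2R,3Z)-1-(benzyloxy)-5-[(tert-butyldimethylsilyl)oxy]-4-iodopent-3-en-2-ol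
Conditions: NaAlH2(OCH2CH2OMe)2, THF, 0 °C; then I2, −78 °C
Reagents that add atoms: iodine, II
Why: Alkoxide-directed trans-hydroalumination puts hydrogen on C11 and aluminium on C12; iodinolysis with retention gives the Z iodide, and the low temperature avoids loss of silyloxide to an allene.

Step 4
Reactants: 5 (2R,3Z)-1-(benzyloxy)-5-[(tert-butyldimethylsilyl)oxy]-4-iodopent-3-en-2-ol; 6 potassium vinyltrifluoroborate
Product: 7 (2R,3E)-1-(benzyloxy)-4-{[(tert-butyldimethylsilyl)oxy]methyl}hexa-3,5-dien-2-ol
Conditions: PdCl2(dppf) (5 mol%), Cs2CO3, THF/H2O (9:1), 70 °C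
Reagents that add atoms: none
Why: Suzuki–Miyaura coupling with retention of alkene geometry, so the vinyl group (future C21–C22) is cis to C10 and the silyloxymethyl (C13) trans.

Step 5
Reactants: 8 3,5-dimethoxy-4-methylbenzoic acid
Product: 9 3,5-dimethoxy-4-methylcyclohexa-2,5-diene-1-carboxylic acid (cis/trans mixture at C25/C14)
Conditions: Li, NH3 (l), THF, −78 °C; then NH4Cl
Reagents that add atoms: none
Why: Birch reduction of a benzoic acid protonates the ipso and para carbons and leaves both enol ethers; the C14 epimers converge later.

Step 6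
Reactants: 9 3,5-dimethoxy-4-methylcyclohexa-2,5-diene-1-carboxylic acid; 7 (2R,3E)-1-(benzyloxy)-4-{[(tert-butyldimethylsilyl)oxy]methyl}hexa-3,5-dien-2-ol
Product: 10 (2R,3E)-1-(benzyloxy)-4-{[(tert-butyldimethylsilyl)oxy]methyl}hexa-3,5-dien-2-yl 3,5-dimethoxy-4-methylcyclohexa-2,5-diene-1-carboxylate
Conditions: DCC, DMAP (10 mol%), CH2Cl2, 0 °C
Reagents that add atoms: none
Why: Steglich esterification proceeds with retention at C10; low temperature limits conjugation of the skipped diene acid.

Step 7
Reactants: 10 (2R,3E)-1-(benzyloxy)-4-{[(tert-butyldimethylsilyl)oxy]methyl}hexa-3,5-dien-2-yl 3,5-dimethoxy-4-methylcyclohexa-2,5-diene-1-carboxylate; 11 iodomethane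
Product: 13 methyl 1-[(2E,4R)-1-(benzyloxy)-4-{[(tert-butyldimethylsilyl)oxy]methyl}hexa-2,5-dien-4-yl]-3,5-dimethoxy-4-methylcyclohexa-2,5-diene-1-carboxylate, via Claisen acid 12 (not isolated)
Conditions: LiN(iPr)2, THF, −78 °C; Me3SiCl/Et3N; −78 → 65 °C; H2O; then MeI, K2CO3, DMF, 23 °C
Reagents that add atoms: none
Why: Ireland–Claisen rearrangement through a chair with the C9 benzyloxymethyl equatorial transfers the C10 configuration to quaternary C12 and gives the E C10=C11 alkene. The ring arms are identical, so ketene acetal geometry is irrelevant, and the carboxylate is then methylated.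

Step 8
Reactants: 13 methyl 1-[(2E,4R)-1-(benzyloxy)-4-{[(tert-butyldimethylsilyl)oxy]methyl}hexa-2,5-dien-4-yl]-3,5-dimethoxy-4-methylcyclohexa-2,5-diene-1-carboxylate
Product: 14 methyl 1-[(2E,4R)-1-(benzyloxy)-4-(hydroxymethyl)hexa-2,5-dien-4-yl]-3,5-dimethoxy-4-methylcyclohexa-2,5-diene-1-carboxylate
Conditions: Bu4NF, AcOH (1:1), THF, 0 → 23 °C
Reagents that add atoms: none
Why: Fluoride removes the primary silyl ether; the acetic acid buffer avoids a free alkoxide, which would close the C13–O/C26 γ-lactone.

Step 9
Reactants: 14 methyl 1-[(2E,4R)-1-(benzyloxy)-4-(hydroxymethyl)hexa-2,5-dien-4-yl]-3,5-dimethoxy-4-methylcyclohexa-2,5-diene-1-carboxylate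
Product: 15 methyl 1-[(2E,4R)-1-(benzyloxy)-4-{[(methylsulfonyl)oxy]methyl}hexa-2,5-dien-4-yl]-3,5-dimethoxy-4-methylcyclohexa-2,5-diene-1-carboxylate
Conditions: MsCl, Et3N, CH2Cl2, −20 °C, directly after step 8
Reagents that add atoms: methanesulfonyl chloride, CS(=O)(=O)Cl
Why: Sulfonylation of the primary alcohol is fast and leaves the enol ethers untouched.

Step 10
Reactants: 15 methyl 1-[(2E,4R)-1-(benzyloxy)-4-{[(methylsulfonyl)oxy]methyl}hexa-2,5-dien-4-yl]-3,5-dimethoxy-4-methylcyclohexa-2,5-diene-1-carboxylate
Product: 17 methyl 7-[(1E)-3-(benzyloxy)prop-1-en-1-yl]-7-ethenyl-4-methyl-3,5-dioxobicyclo[2.2.2]octane-1-carboxylate (bridgeheads C25 and C14, ketones C16 and C31, C12 as set in step 7), via dione mesylate 16 (not isolated)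
Conditions: 1 M HCl, THF, 0 → 23 °C; then Cs2CO3, DMF, 80 °C
Reagents that add atoms: water, O
Why: Hydrolysis of both enol ethers gives the 2-methylcyclohexane-1,3-dione, whose C14 carbon displaces the C13 mesylate in a six-membered closure to the bicyclo[2.2.2]octane. O-alkylation would give a bridgehead enol ether, and the β-carbons of the neopentyl centre are sp2, which lowers the usual hindrance.

Step 11
Reactants: 17 methyl 7-[(1E)-3-(benzyloxy)prop-1-en-1-yl]-7-ethenyl-4-methyl-3,5-dioxobicyclo[2.2.2]octane-1-carboxylate; 11 iodomethane
Product: 18 the C18-methyl dione, methyl 7-[(1E)-3-(benzyloxy)prop-1-en-1-yl]-7-ethenyl-2,4-dimethyl-3,5-dioxobicyclo[2.2.2]octane-1-carboxylate, with the methyl on the bridge syn to the vinyl group, pointing away from C12, and C18–H facing C12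
Conditions: C2-symmetric LiN[CH(CH3)Ph]2 of the handedness that removes the C18 proton, LiCl, THF, −78 °C; then MeI, −78 → −40 °C
Reagents that add atoms: none
Why: The C18 and C30 methylenes are mirror-like and the substrate cannot tell them apart, so a chiral lithium amide (enantiotopos-selective deprotonation of ketones) chooses the C18 proton. Iodomethane then enters anti to the vinyl group on C12, which leaves C18–H pointing at C12.

Step 12
Reactants: 18 the C18-methyl dione
Product: 19 the bis(ethylene ketal) of 18 (dioxolanes at C16 and C31)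
Conditions: (Me3SiOCH2)2, Me3SiOTf (10 mol%), CH2Cl2, −78 → −20 °C
Reagents that add atoms: 1,2-bis(trimethylsilyloxy)ethane, C[Si](C)(C)OCCO[Si](C)(C)C
Why: Silyl triflate-catalysed ketalization with the bis-silyl ether of glycol is driven by disiloxane formation and reaches the hindered C16 carbonyl without epimerizing C18.

Step 13
Reactants: 19 the bis(ethylene ketal) vinyl compound
Product: 20 the C12-acetyl bicyclo[2.2.2]octane bis-ketal methyl ester (insertion substrate; acetyl on the C12 position facing C18, (E)-3-(benzyloxy)prop-1-enyl on the other)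
Conditions: PdCl2 (10 mol%), CuCl, O2 (1 atm), DMF/H2O (7:1), 23 °C
Reagents that add atoms: water, O
Why: Tsuji–Wacker oxidation converts the terminal vinyl group into the methyl ketone (Markovnikov); the internal allylic-ether alkene reacts much more slowly.

Step 14
Reactants: 20 the C12-acetyl bis-ketal methyl ester; 21 (trimethylsilyl)diazomethane
Product: 22 the isotwistene bis-ketal methyl ester (ring C = C12–C21(CH3)=C20H–C18–C25, C18 quaternary)
Conditions: Me3SiCHN2, n-BuLi, THF, −78 °C; then −78 → 23 °C
Reagents that add atoms: none
Why: The lithium salt of 21 adds to the C21 carbonyl, loss of lithium trimethylsilanolate gives the diazoalkene, and loss of N2 gives the alkylidene carbene C21=C20. The singlet carbene inserts in one concerted step, through a five-centre cyclic transition state, into the C18–H bond 1,5 to C20, forming C18–C20 and leaving C20=C21; the closest known type is the 1,5 C–H insertion of alkylidene carbenes made from ketones and lithiated (trimethylsilyl)diazomethane. Ring C closes by this σ-bond insertion, not by a polar cyclization, so only the 1,5 distance matters. C18 becomes quaternary with retention, so its configuration is that of the C18–H bond set in step 11. The acetyl faces the C18 bridge, so C30–H2 is out of reach; C10–H is vinylic, and cyclopropanation of C10=C11 would need a bicyclo[2.1.0]pentene. C13–H would give a cyclobutene and C26 is a carbonyl carbon. Both ring ketones are ketals, so they are neither attacked nor enolized and C18–H is not α to a carbonyl. A 1,2-shift to an alkyne is slow for dialkyl alkylidene carbenes.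

Step 15
Reactants: 22 the isotwistene bis-ketal methyl ester
Product: 23 the C26 primary alcohol
Conditions: LiAlH4, THF, 0 → 66 °C
Reagents that add atoms: none
Why: Hydride reduction of the only carbonyl group; ketals, alkenes and the benzyl ether are inert.

Step 16
Reactants: 23 the C26 primary alcohol
Product: 24 the C31 ketone with the C16 dioxolane retained
Conditions: pyridinium p-toluenesulfonate, acetone/H2O (10:1), 40 °C
Reagents that add atoms: water, O
Why: The C16 dioxolane is flanked by two quaternary carbons (C14, C18), which hinders water attack on its oxocarbenium ion, so the C31 ketal should hydrolyse first.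

Step 17
Reactants: 24 the C31 ketone with the C16 dioxolane
Product: 26 the β-keto γ-lactone (C25–C26–O27–C28(=O)–C30; C30 epimers and enol), via mixed methyl carbonate 25 (not isolated)
Conditions: NaH, (MeO)2CO, THF, 66 °C; then aq. NH4Cl
Reagents that add atoms: dimethyl carbonate, COC(=O)OC
Why: The C26 alkoxide forms the methyl carbonate, and the C31 enolate, which can form only toward C30, acylates on it in a five-membered Claisen-type closure.

Step 18
Reactants: 26 the β-keto γ-lactone
Product: 28 the trans hydroxy lactone (C31–OH toward the C16 bridge, C28 on C30 toward the C12 bridge, as in the target), via C30-epimeric hydroxy lactone 27 (not isolated)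
Conditions: NaBH4, CeCl3·7H2O, MeOH/THF, −40 °C; then DBU, toluene, 60 °C
Reagents that add atoms: none
Why: The C16 dioxolane blocks the face of C31 toward that bridge, so hydride enters from the C13 side and the hydroxyl ends toward C16. The adduct with C28 and the hydroxyl eclipsed is then epimerized at C30 through the lactone enol to the strain-free trans isomer.

Step 19
Reactants: 28 the trans hydroxy lactone
Product: 29 the C22 enal (C20=C21–CHO)
Conditions: SeO2, 1,4-dioxane, 80 °C
Reagents that add atoms: selenium dioxide, O=[Se]=O
Why: Allylic oxidation by ene reaction and [2,3] shift; the C22 methyl is the only allylic C–H position of the trisubstituted alkene, because C12 and C18 are quaternary.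

Step 20
Reactants: 29 the C22 enal
Product: 30 the C22 enal with the C16 ketone
Conditions: 2 M HCl, THF, 50 °C
Reagents that add atoms: water, O
Why: Acid hydrolysis of the hindered dioxolane is done now, when the only alkenes are the acid-stable enal and the allylic ether.

Step 21
Reactants: 30 the C22 enal with the C16 ketone
Product: 31 the allylic alcohol C20=C21–CH(OH)CH3 (C22 epimers)
Conditions: MeTi(OiPr)3, THF, −40 → 0 °C
Reagents that add atoms: methyltitanium triisopropoxide, C[Ti](OC(C)C)(OC(C)C)OC(C)C
Why: The methyltitanium reagent adds 1,2 to aldehydes and spares the hindered ketone and the lactone; the new carbinol centre is removed in the next step.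

Step 22
Reactants: 31 the allylic alcohol
Product: 32 the enone C20=C21–C(=O)CH3
Conditions: MnO2, CH2Cl2, 23 °C
Reagents that add atoms: none
Why: MnO2 oxidizes the allylic alcohol only, so the saturated C31 hydroxyl needs no protection.

Step 23
Reactants: 32 the enone
Product: 33 the saturated C21 methyl ketone with a 3-hydroxypropyl chain (acetyl on the ring C face syn to C26)
Conditions: H2 (1 atm), Pd/C, EtOAc, 23 °C; then DBU (cat.), CH2Cl2
Reagents that add atoms: none
Why: One hydrogenation saturates the enone and the chain alkene and removes the benzyl ether. C21 is α to the ketone and is equilibrated through the enol; the epimer with the acetyl on the C26 face is the only one from which ring B can close cis, and the other is recycled.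

Step 24
Reactants: 33 the saturated methyl ketone with the 3-hydroxypropyl chain
Product: 34 the C9 aldehyde
Conditions: TEMPO (10 mol%), PhI(OAc)2, CH2Cl2, 23 °C
Reagents that add atoms: none
Why: The oxoammonium oxidation is selective for the primary alcohol over the hindered secondary C31 hydroxyl.

Step 25
Reactants: 34 the C9 aldehyde; 35 isopropyltriphenylphosphonium iodide
Product: 36 the trisubstituted alkene C9H=C2(CH3)2
Conditions: n-BuLi, THF, 0 °C (ylide); then 34, −78 → 0 °C
Reagents that add atoms: none
Why: Wittig olefination; the aldehyde reacts far faster than the hindered ketones, and inverse addition at low temperature limits enolate side reactions.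

Step 26
Reactants: 36 the trisubstituted alkene; 37 formaldehyde (as paraformaldehyde)
Product: 38 the homoallylic alcohol C9H(CH2OH)(isopropenyl) (C9 epimers; C8 introduced)
Conditions: (CH2O)n, Me2AlCl, CH2Cl2, −78 → 0 °C
Reagents that add atoms: none
Why: Lewis acid-promoted carbonyl-ene reaction; formaldehyde bonds to the less substituted alkene carbon (C9) and a methyl hydrogen is transferred, and this is much faster at low temperature than an ene reaction with the hindered C22 ketone.

Step 27
Reactants: 38 the homoallylic alcohol
Product: 40 the conjugated aldehyde C9(=C(CH3)2)–CHO, via deconjugated aldehyde 39 (not isolated)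
Conditions: TEMPO (10 mol%), PhI(OAc)2, CH2Cl2, 23 °C; then DBU (20 mol%)
Reagents that add atoms: none
Why: Selective oxidation of the primary alcohol, then base-mediated migration of the double bond into conjugation, which also removes the C9 stereocentre.

Step 28
Reactants: 40 the conjugated aldehyde; 41 methyl bis(2,2,2-trifluoroethyl)phosphonoacetate
Product: 42 the methyl (2Z)-dienoate C9(=C(CH3)2)–C8H=C7H–CO2CH3
Conditions: KN(SiMe3)2, 18-crown-6, THF, −78 °C
Reagents that add atoms: none
Why: Still–Gennari olefination gives the Z enoate under kinetic control; the stabilized phosphonate anion does not deprotonate the ketones or the hydroxyl.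

Step 29
Reactants: 42 the methyl (2Z)-dienoate
Product: 43 the target, CNP0360620.3
Conditions: Me2AlCl (4 equiv), CH2Cl2, −78 → 0 °C
Reagents that add atoms: none
Why: Proposed new method: the aluminium-complexed C22 ketone is attacked by C9, the γ-carbon of the dienoate, giving a tertiary C2 cation that the cis ester carbonyl traps with loss of chloromethane, so ring B, the spiro centre and ring A form together; the closest known types are Lewis acid Prins/carbonyl-ene cyclizations of ketones and halolactonization of dienoic esters. The methyl on C22 cannot occupy the axial site against C26, so O24 goes there, and an antiperiplanar open transition state puts C2 anti to O24, which is the target configuration at C22 and C9.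

## Compound list

1 | 2-(benzyloxy)acetyl chloride | O=C(Cl)COCc1ccccc1 | starting material
2 | tert-butyldimethyl(prop-2-yn-1-yloxy)silane | C#CCO[Si](C)(C)C(C)(C)C | starting material
3 | 1-(benzyloxy)-5-[(tert-butyldimethylsilyl)oxy]pent-3-yn-2-one | O=C(COCc1ccccc1)C#CCO[Si](C)(C)C(C)(C)C | intermediate
4 | (2R)-1-(benzyloxy)-5-[(tert-butyldimethylsilyl)oxy]pent-3-yn-2-ol | O[C@@H](COCc1ccccc1)C#CCO[Si](C)(C)C(C)(C)C | intermediate
5 | (2R,3Z)-1-(benzyloxy)-5-[(tert-butyldimethylsilyl)oxy]-4-iodopent-3-en-2-ol | O[C@@H](COCc1ccccc1)/C=C(\I)CO[Si](C)(C)C(C)(C)C | intermediate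
6 | potassium vinyltrifluoroborate | C=C[B-](F)(F)F.[K+] | starting material
7 | (2R,3E)-1-(benzyloxy)-4-{[(tert-butyldimethylsilyl)oxy]methyl}hexa-3,5-dien-2-ol | O[C@@H](COCc1ccccc1)/C=C(\C=C)CO[Si](C)(C)C(C)(C)C | intermediate
8 | 3,5-dimethoxy-4-methylbenzoic acid | COc1cc(C(=O)O)cc(OC)c1C | starting material
9 | 3,5-dimethoxy-4-methylcyclohexa-2,5-diene-1-carboxylic acid (cis/trans mixture) | COC1=CC(C(=O)O)C=C(OC)C1C | intermediate
10 | (2R,3E)-1-(benzyloxy)-4-{[(tert-butyldimethylsilyl)oxy]methyl}hexa-3,5-dien-2-yl 3,5-dimethoxy-4-methylcyclohexa-2,5-diene-1-carboxylate | COC1=CC(C(=O)O[C@@H](COCc2ccccc2)/C=C(\C=C)CO[Si](C)(C)C(C)(C)C)C=C(OC)C1C | intermediate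
11 | iodomethane | CI | starting material
12 | Claisen acid: 1-[(2E,4R)-1-(benzyloxy)-4-{[(tert-butyldimethylsilyl)oxy]methyl}hexa-2,5-dien-4-yl]-3,5-dimethoxy-4-methylcyclohexa-2,5-diene-1-carboxylic acid | OC(=O)C1(C=C(OC)C(C)C(OC)=C1)[C@@](CO[Si](C)(C)C(C)(C)C)(C=C)/C=C/COCc2ccccc2 | intermediate
13 | methyl ester of 12 | COC(=O)C1(C=C(OC)C(C)C(OC)=C1)[C@@](CO[Si](C)(C)C(C)(C)C)(C=C)/C=C/COCc2ccccc2 | intermediate
14 | methyl 1-[(2E,4R)-1-(benzyloxy)-4-(hydroxymethyl)hexa-2,5-dien-4-yl]-3,5-dimethoxy-4-methylcyclohexa-2,5-diene-1-carboxylate | COC(=O)C1(C=C(OC)C(C)C(OC)=C1)[C@@](CO)(C=C)/C=C/COCc2ccccc2 | intermediate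
15 | C13 mesylate of 14 | COC(=O)C1(C=C(OC)C(C)C(OC)=C1)[C@@](COS(C)(=O)=O)(C=C)/C=C/COCc2ccccc2 | intermediate
16 | dione mesylate (2-methylcyclohexane-1,3-dione form of 15) | COC(=O)C1(CC(=O)C(C)C(=O)C1)[C@@](COS(C)(=O)=O)(C=C)/C=C/COCc2ccccc2 | intermediate
17 | methyl 7-[(1E)-3-(benzyloxy)prop-1-en-1-yl]-7-ethenyl-4-methyl-3,5-dioxobicyclo[2.2.2]octane-1-carboxylate | C=C[C@]1(/C=C/COCc3ccccc3)CC2(C)C(=O)CC1(C(=O)OC)CC2=O | intermediate
18 | C18-methyl dione (methyl on the bridge syn to vinyl, anti to C12; C18–H toward C12) | C=C[C@]1(/C=C/COCc3ccccc3)C[C@]2(C)C(=O)[C@@H](C)[C@@]1(C(=O)OC)CC2=O | intermediate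
19 | bis(ethylene ketal) of 18 | C=C[C@]1(/C=C/COCc5ccccc5)C[C@]2(C)C3(OCCO3)[C@@H](C)[C@@]1(C(=O)OC)CC24OCCO4 | intermediate
20 | C12-acetyl bicyclo[2.2.2]octane bis-ketal methyl ester with (E)-3-(benzyloxy)prop-1-enyl on C12 | CC(=O)[C@]1(/C=C/COCc5ccccc5)C[C@]2(C)C3(OCCO3)[C@@H](C)[C@@]1(C(=O)OC)CC24OCCO4 | intermediate
21 | (trimethylsilyl)diazomethane | C[Si](C)(C)C=[N+]=[N-] | starting material
22 | isotwistene bis-ketal methyl ester (C20=C21, quaternary C18) | CC1=C[C@@]2(C)C3(OCCO3)[C@@]4(C)C[C@]1(/C=C/COCc6ccccc6)[C@]2(C(=O)OC)CC45OCCO5 | intermediate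
23 | C26 primary alcohol of 22 | CC1=C[C@@]2(C)C3(OCCO3)[C@@]4(C)C[C@]1(/C=C/COCc6ccccc6)[C@]2(CO)CC45OCCO5 | intermediate
24 | C31 ketone, C16 dioxolane, C26 alcohol | CC1=C[C@@]2(C)C3(OCCO3)[C@@]4(C)C[C@]1(/C=C/COCc6ccccc6)[C@]2(CO)CC4=O | intermediate
25 | mixed methyl carbonate of 24 | CC1=C[C@@]2(C)C3(OCCO3)[C@@]4(C)C[C@]1(/C=C/COCc6ccccc6)[C@]2(COC(=O)OC)CC4=O | intermediate
26 | β-keto γ-lactone (C30 unfixed) | CC1=C[C@@]2(C)C3(OCCO3)[C@@]4(C)C[C@]1(/C=C/COCc6ccccc6)[C@@]25COC(=O)C5C4=O | intermediate
27 | cis hydroxy lactone (C30 epimer of 28) | CC1=C[C@@]2(C)C3(OCCO3)[C@@]4(C)C[C@]1(/C=C/COCc6ccccc6)[C@@]25COC(=O)[C@H]5[C@H]4O | intermediate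
28 | trans hydroxy lactone (C30, C31 as in the target) | CC1=C[C@@]2(C)C3(OCCO3)[C@@]4(C)C[C@]1(/C=C/COCc6ccccc6)[C@@]25COC(=O)[C@@H]5[C@H]4O | intermediate
29 | C22 enal, C16 dioxolane | O=CC1=C[C@@]2(C)C3(OCCO3)[C@@]4(C)C[C@]1(/C=C/COCc6ccccc6)[C@@]25COC(=O)[C@@H]5[C@H]4O | intermediate
30 | C22 enal, C16 ketone | O=CC1=C[C@@]2(C)C(=O)[C@@]4(C)C[C@]1(/C=C/COCc6ccccc6)[C@@]25COC(=O)[C@@H]5[C@H]4O | intermediate
31 | allylic alcohol (C22 epimers) | CC(O)C1=C[C@@]2(C)C(=O)[C@@]4(C)C[C@]1(/C=C/COCc6ccccc6)[C@@]25COC(=O)[C@@H]5[C@H]4O | intermediate
32 | enone C20=C21–C(=O)CH3 | CC(=O)C1=C[C@@]2(C)C(=O)[C@@]4(C)C[C@]1(/C=C/COCc6ccccc6)[C@@]25COC(=O)[C@@H]5[C@H]4O | intermediate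
33 | saturated C21 methyl ketone, 3-hydroxypropyl chain | CC(=O)[C@@H]1C[C@@]2(C)C(=O)[C@@]4(C)C[C@]1(CCCO)[C@@]25COC(=O)[C@@H]5[C@H]4O | intermediate
34 | C9 aldehyde | CC(=O)[C@@H]1C[C@@]2(C)C(=O)[C@@]4(C)C[C@]1(CCC=O)[C@@]25COC(=O)[C@@H]5[C@H]4O | intermediate
35 | isopropyltriphenylphosphonium iodide | CC(C)[P+](c1ccccc1)(c1ccccc1)c1ccccc1.[I-] | starting material
36 | trisubstituted alkene C9H=C(CH3)2 | CC(=O)[C@@H]1C[C@@]2(C)C(=O)[C@@]4(C)C[C@]1(CCC=C(C)C)[C@@]25COC(=O)[C@@H]5[C@H]4O | intermediate
37 | formaldehyde (used as paraformaldehyde) | C=O | starting material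
38 | homoallylic alcohol C9H(CH2OH)(isopropenyl) (C9 epimers) | CC(=O)[C@@H]1C[C@@]2(C)C(=O)[C@@]4(C)C[C@]1(CCC(CO)C(C)=C)[C@@]25COC(=O)[C@@H]5[C@H]4O | intermediate
39 | deconjugated aldehyde C9H(CHO)(isopropenyl) | CC(=O)[C@@H]1C[C@@]2(C)C(=O)[C@@]4(C)C[C@]1(CCC(C=O)C(C)=C)[C@@]25COC(=O)[C@@H]5[C@H]4O | intermediate
40 | conjugated aldehyde C9(=C(CH3)2)–CHO | CC(=O)[C@@H]1C[C@@]2(C)C(=O)[C@@]4(C)C[C@]1(CCC(C=O)=C(C)C)[C@@]25COC(=O)[C@@H]5[C@H]4O | intermediate
41 | methyl bis(2,2,2-trifluoroethyl)phosphonoacetate | COC(=O)CP(=O)(OCC(F)(F)F)OCC(F)(F)F | starting material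
42 | methyl (2Z)-dienoate C9(=C(CH3)2)–CH=CH–CO2CH3 | CC(=O)[C@@H]1C[C@@]2(C)C(=O)[C@@]4(C)C[C@]1(CCC(/C=C\C(=O)OC)=C(C)C)[C@@]25COC(=O)[C@@H]5[C@H]4O | intermediate
43 | CNP0360620.3 | CC1(C)OC(=O)C=C[C@]12CC[C@]13C[C@]4(C)C(=O)[C@](C)(C[C@H]1[C@@]2(C)O)[C@]31COC(=O)[C@@H]1[C@H]4O | target

## Step count and least certain steps

Total: 29 steps. Longest linear sequence: 28 steps (steps 1–4, then 6–29); step 5 is a one-step side branch.

Step 29 (spirolactonization). The dienoate is a weak π-nucleophile and the C22 ketone is hindered. Adventitious acid could instead close ring A by protonation at C9, the C2 cation could lose a proton before the ester traps it, or the wrong C21 epimer could fail to react. Fallback: from 42, hydrolyse the methyl ester with Me3SnOH (1,2-dichloroethane, 80 °C) to the (2Z)-dienoic acid F1. Bromolactonize it with N-bromosuccinimide and NaHCO3 (bromonium at C9, carboxylate at C2) to the 5-bromo-6,6-dimethyl-5,6-dihydropyran-2-one F2. Treat F2 with SmI2 in THF at −78 °C: the samarium dienolate adds through C9 to the C22 ketone (Reformatsky-type closure of a six-membered ring), rejoining the route at 43.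

Step 14 (key step). The lithiated diazo reagent may enolize the hindered methyl ketone rather than add to it, which returns starting material, or the carbene may be diverted to the ester oxygen. Fallback: from 20, chloromethylenate the ketone with Ph3P=CHCl (Wittig) to the vinyl chloride F3, then treat with KN(SiMe3)2 in ether. α-Elimination gives the same alkylidene carbene by a path that needs no addition to the carbonyl under enolizing conditions, rejoining at 22.

Step 11 (C18 methylation). The chiral amide may discriminate poorly between the mirror-like C18 and C30 protons, giving the regioisomeric methyl ketone. Fallback: from 17, reduce the C31 carbonyl with catalyst control (Corey–Bakshi–Shibata reduction, oxazaborolidine antipode chosen for C31) to the hydroxy ketone F7. Methylate its only enolizable position with LiN(iPr)2 (2 equiv) and iodomethane to give F8, then oxidize the carbinol with Dess–Martin periodinane, rejoining at 18.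

Step 10 (cage closure). Displacement at the neopentyl C13 may be slow enough for the ester carbonyl to participate and give the C26/C13 lactone, or for the mesylate to eliminate or hydrolyse. Fallback: from 14, oxidize to the C13 aldehyde F4 (Parikh–Doering). Hydrolyse the enol ethers with aqueous HCl so that the 2-methyl-1,3-dione adds to the aldehyde (intramolecular aldol) to give the C13-hydroxy cage F5. Convert F5 into the phenyl thionocarbonate F6 and deoxygenate with Bu3SnH and AIBN at high stannane concentration (Barton–McCombie), rejoining at 17.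

Step 18 (C31 reduction, C30 epimerization). Facial selectivity at C31 rests on the C16 dioxolane, and the base step may dehydrate the β-hydroxy lactone instead of epimerizing C30. Fallback: from 26, hydrogenate with RuCl2[(S)-BINAP] (or its antipode) in methanol. The catalyst-controlled dynamic kinetic resolution of α-substituted cyclic β-keto esters gives the trans hydroxy ester directly, rejoining at 28 with no compound outside the list (F0: none).

Step 16 (selective ketal hydrolysis). Both dioxolanes may hydrolyse at similar rates, losing the C16 mask that steers step 18. Fallback: from 23, hydrolyse both ketals with aqueous HCl to the diketone alcohol F9 and form the lactone with NaH and dimethyl carbonate to give F10 (C16 is not enolizable). Set C31 and C30 by the ruthenium–BINAP hydrogenation named above to give F11, then oxidize the allylic methyl with SeO2, rejoining at 30.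

## Further compounds

F1 | step 29 | (2Z)-dienoic acid from 42 | CC(=O)[C@@H]1C[C@@]2(C)C(=O)[C@@]4(C)C[C@]1(CCC(/C=C\C(O)=O)=C(C)C)[C@@]25COC(=O)[C@@H]5[C@H]4O
F2 | step 29 | 5-bromo-6,6-dimethyl-5,6-dihydropyran-2-one on the C10–C11 chain (C9 epimers) | CC(=O)[C@@H]1C[C@@]2(C)C(=O)[C@@]4(C)C[C@]1(CCC6(Br)C=CC(=O)OC6(C)C)[C@@]25COC(=O)[C@@H]5[C@H]4O
F3 | step 14 | vinyl chloride from 20 (E/Z mixture) | ClC=C(C)[C@]1(/C=C/COCc5ccccc5)C[C@]2(C)C3(OCCO3)[C@@H](C)[C@@]1(C(=O)OC)CC24OCCO4
F4 | step 10 | C13 aldehyde from 14 | COC(=O)C1(C=C(OC)C(C)C(OC)=C1)[C@@](C=O)(C=C)/C=C/COCc2ccccc2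
F5 | step 10 | C13-hydroxy cage dione (C13 epimers) | C=C[C@]1(/C=C/COCc3ccccc3)C(O)C2(C)C(=O)CC1(C(=O)OC)CC2=O
F6 | step 10 | phenyl thionocarbonate of F5 | C=C[C@]1(/C=C/COCc3ccccc3)C(OC(=S)Oc4ccccc4)C2(C)C(=O)CC1(C(=O)OC)CC2=O
F7 | step 11 | C31-hydroxy C16-ketone (C31 epimer unfixed) | C=C[C@]1(/C=C/COCc3ccccc3)C[C@]2(C)C(=O)C[C@@]1(C(=O)OC)CC2O
F8 | step 11 | C18-methylated hydroxy ketone | C=C[C@]1(/C=C/COCc3ccccc3)C[C@]2(C)C(=O)[C@@H](C)[C@@]1(C(=O)OC)CC2O
F9 | step 16 | diketone alcohol (both ketals removed) | CC1=C[C@@]2(C)C(=O)[C@@]4(C)C[C@]1(/C=C/COCc6ccccc6)[C@]2(CO)CC4=O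
F10 | step 16 | β-keto γ-lactone with free C16 ketone | CC1=C[C@@]2(C)C(=O)[C@@]4(C)C[C@]1(/C=C/COCc6ccccc6)[C@@]25COC(=O)C5C4=O
F11 | step 16 | trans hydroxy lactone with free C16 ketone | CC1=C[C@@]2(C)C(=O)[C@@]4(C)C[C@]1(/C=C/COCc6ccccc6)[C@@]25COC(=O)[C@@H]5[C@H]4O
F0 | step 18 | none | none
A1 | alternative 1 | lactone-fused bicyclo[2.2.2]octenone C31 pinacol boronate | COC(=O)CCCC1=C[C@]2(C)C(=O)[C@](C)(C/C=C/C)[C@]13COC(=O)[C@@H]3[C@H]2B4OC(C)(C)C(C)(C)O4
A2 | alternative 2 | bicyclo[3.2.1]octan-8-one ketol | COC(=O)[C@]12C[C@H](C)[C@@H](O)[C@](C)(C[C@H]1C(C)=C)C2=O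
A3 | alternative 2 | methacrolein | C=C(C)C=O
A4 | alternative 3 | spiro α,α-dichlorocyclobutanone at C25 | COC(=O)[C@]12C[C@@](C)(COCc3ccc(OC)cc3)C(=O)[C@](C)(C[C@H]1C4(C)OCCO4)[C@]25CC(=O)C5(Cl)Cl
A5 | alternative 3 | dichloroketene | ClC(Cl)=C=O
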